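**Plan**

- Lactone numbering used in the discussion: O1, C2 (carbonyl), C3 (methyl-bearing), C4 (carboxyl-bearing), C5 (stereocentre carrying the 13-acetoxytridecyl chain). Within this ring, C2, C3 and the C3 methyl are the three carbons of a pyruvate ester, and C4 with its carboxyl plus C5 with O1 are the α-carbon, ester and carbinol of a β-hydroxy ester.
- Retrosynthesis: the C3=C4 alkene is traced back to a tertiary C3 alcohol; then C3–C4 and O1–C2 are cut together (aldol plus lactonisation), giving methyl pyruvate and a protected (R)-3,16-dihydroxyhexadecanoate.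
- The chain is cut between C4 and C5 of that hexadecanoate (acetoacetate numbering), giving tert-butyl acetoacetate and silyl-protected 12-bromododecan-1-ol.
- Forward: the chain is joined first by dianion alkylation, the carbinol is set by hydrogenation, the only ring is closed in the aldol–lactonisation, then dehydration, silyl-to-acetyl exchange and ester acidolysis.
- Stereochemistry: the single (R) centre comes from (R)-BINAP–ruthenium hydrogenation of the β-keto ester; no bond to it is broken afterwards, and once the butenolide exists only weak bases or acids are used.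

Key step: step 4

Remark: systematic names number the ring as a furan, so lactone C5 appears there as C2; the target is (R) at that carbon as read from its SMILES, and LDA is taken as the commercial solution.

**Step 1**
Reactants: 1 12-bromododecan-1-ol
Product: 2 (12-bromododecyloxy)triisopropylsilane
Conditions: TIPSCl, imidazole, CH2Cl2, 0 °C to rt
Reagents that add atoms: triisopropylsilyl chloride, CC(C)[Si](Cl)(C(C)C)C(C)C
Why: Routine silyl ether protection of a primary alcohol, with the bulky triisopropylsilyl group chosen because it must later survive an alkyllithium, warm methanol under hydrogen and two equivalents of lithium amide.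

**Step 2**
Reactants: 3 tert-butyl acetoacetate; 2 (12-bromododecyloxy)triisopropylsilane
Product: 5 tert-butyl 3-oxo-16-[(triisopropylsilyl)oxy]hexadecanoate, via sodium lithium dianion of tert-butyl acetoacetate 4 (not isolated)
Conditions: NaH, THF, 0 °C; n-BuLi, 0 °C; then 2, 0 °C to rt; 1 M HCl quench
Reagents that add atoms: none
Why: Weiler-type γ-alkylation of an acetoacetate dianion, in which the more basic terminal carbon displaces the primary bromide by SN2 and the C2 methylene is left untouched.

**Step 3**
Reactants: 5 tert-butyl 3-oxo-16-[(triisopropylsilyl)oxy]hexadecanoate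
Product: 6 tert-butyl (R)-3-hydroxy-16-[(triisopropylsilyl)oxy]hexadecanoate
Conditions: [RuCl2((R)-BINAP)]2·NEt3 (cat.), H2 (4 atm), MeOH/CH2Cl2, 45 °C
Reagents that add atoms: none
Why: Noyori asymmetric hydrogenation of a β-keto ester, in which the ester carbonyl chelates divalent ruthenium and the (R)-BINAP ligand should direct hydride to the face giving the (R)-carbinol, as for simple 3-oxoalkanoates; tert-butyl ester and silyl ether are expected to tolerate the mild conditions.

**Step 4**
Reactants: 6 tert-butyl (R)-3-hydroxy-16-[(triisopropylsilyl)oxy]hexadecanoate; 7 methyl pyruvate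
Product: 10 tert-butyl (2R)-4-hydroxy-4-methyl-5-oxo-2-{13-[(triisopropylsilyl)oxy]tridecyl}tetrahydrofuran-3-carboxylate (mixture of epimers at the two new ring carbons), via lithium alkoxide enolate dianion 8 (not isolated), via open-chain dilithium aldolate 9 (not isolated)
Conditions: LDA (2.2 equiv), THF, −78 to −20 °C; 7, −78 to 0 °C; AcOH quench
Reagents that add atoms: none
Why: Two equivalents of LDA remove first the hydroxyl proton and then an α-proton of 6, and the chelated alkoxide–enolate 8 attacks through its α-carbon the ketone carbonyl of 7, the more electrophilic of the two pyruvate carbonyls, forming the C3–C4 bond in aldolate 9. The closest known reaction type is the Fráter–Seebach aldol addition of β-hydroxy ester dianions to aldehydes and ketones, followed by alkoxide lactonisation of a γ-hydroxy ester. On warming, the secondary alkoxide at C5 adds to the methyl ester carbonyl and expels methoxide, a 5-exo-trig acyl substitution that forms O1–C2 and closes the only ring; the tert-butyl ester is not attacked because it is hindered and could only give a four-membered lactone. The new centre at C4 should arise mainly trans to the chain (attack anti to the C5 substituent on the six-membered lithium chelate) and that at C3 is not controlled, which is acceptable because both become sp2 in step 5. The step must preserve the C5 configuration and favour carbonyl addition over proton transfer: C5 bears no acidic hydrogen and its lithium alkoxide is too poor a leaving group for β-elimination, and addition at −78 °C to the highly electrophilic α-keto ester should outrun deprotonation of the pyruvate methyl group.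

**Step 5**
Reactants: 10 tert-butyl (2R)-4-hydroxy-4-methyl-5-oxo-2-{13-[(triisopropylsilyl)oxy]tridecyl}tetrahydrofuran-3-carboxylate
Product: 12 tert-butyl (2R)-4-methyl-5-oxo-2-{13-[(triisopropylsilyl)oxy]tridecyl}-2,5-dihydrofuran-3-carboxylate, via tertiary mesylate 11 (not isolated)
Conditions: MsCl, Et3N, DMAP (cat.), CH2Cl2, 0 °C to rt
Reagents that add atoms: none
Why: Mesylation of the tertiary alcohol followed by E1cB elimination (the C4 hydrogen is α to the tert-butyl ester and the mesylate is β to it), which needs no antiperiplanar geometry, so all epimers should converge on the doubly conjugated tetrasubstituted alkene while C5 is not touched.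

**Step 6**
Reactants: 12 tert-butyl (2R)-4-methyl-5-oxo-2-{13-[(triisopropylsilyl)oxy]tridecyl}-2,5-dihydrofuran-3-carboxylate
Product: 13 tert-butyl (2R)-2-(13-hydroxytridecyl)-4-methyl-5-oxo-2,5-dihydrofuran-3-carboxylate
Conditions: HF·pyridine, THF/pyridine, 0 °C to rt
Reagents that add atoms: none
Why: Fluoride-driven silyl ether cleavage under buffered acidic conditions, chosen over basic fluoride so that the γ-hydrogen of the butenolide at C5 is not exposed to base; the tert-butyl ester and lactone should be inert.

**Step 7**
Reactants: 13 tert-butyl (2R)-2-(13-hydroxytridecyl)-4-methyl-5-oxo-2,5-dihydrofuran-3-carboxylate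
Product: 14 tert-butyl (2R)-2-(13-acetoxytridecyl)-4-methyl-5-oxo-2,5-dihydrofuran-3-carboxylate
Conditions: Ac2O, pyridine, DMAP (cat.), CH2Cl2, 0 °C to rt
Reagents that add atoms: acetic anhydride, CC(=O)OC(C)=O
Why: DMAP-catalysed acetylation of the only free hydroxyl group, with pyridine too weak a base to deprotonate C5.

**Step 8**
Reactants: 14 tert-butyl (2R)-2-(13-acetoxytridecyl)-4-methyl-5-oxo-2,5-dihydrofuran-3-carboxylate
Product: 15 (2R)-2-(13-acetoxytridecyl)-4-methyl-5-oxo-2,5-dihydrofuran-3-carboxylic acid
Conditions: TFA/CH2Cl2 (1:4), 0 °C to rt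
Reagents that add atoms: none
Why: Acidolysis of the tert-butyl ester through the tert-butyl cation with loss of isobutene, conditions under which the primary acetate, the butenolide and the C5 centre should remain intact.

**Compound list**

1 | 12-bromododecan-1-ol | OCCCCCCCCCCCCBr | starting material
2 | (12-bromododecyloxy)triisopropylsilane | CC(C)[Si](C(C)C)(C(C)C)OCCCCCCCCCCCCBr | intermediate
3 | tert-butyl acetoacetate | CC(=O)CC(=O)OC(C)(C)C | starting material
4 | sodium lithium dianion of tert-butyl acetoacetate | [Li+].[Na+].C=C([O-])C=C([O-])OC(C)(C)C | intermediate (not isolated)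
5 | tert-butyl 3-oxo-16-[(triisopropylsilyl)oxy]hexadecanoate | CC(C)[Si](C(C)C)(C(C)C)OCCCCCCCCCCCCCC(=O)CC(=O)OC(C)(C)C | intermediate
6 | tert-butyl (R)-3-hydroxy-16-[(triisopropylsilyl)oxy]hexadecanoate | CC(C)[Si](C(C)C)(C(C)C)OCCCCCCCCCCCCC[C@@H](O)CC(=O)OC(C)(C)C | intermediate
7 | methyl pyruvate | CC(=O)C(=O)OC | starting material
8 | dilithium (R)-1-tert-butoxy-16-[(triisopropylsilyl)oxy]hexadec-1-ene-1,3-bis(olate), the alkoxide–enolate dianion of 6 | [Li+].[Li+].CC(C)[Si](C(C)C)(C(C)C)OCCCCCCCCCCCCC[C@@H]([O-])C=C([O-])OC(C)(C)C | intermediate (not isolated)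
9 | dilithium dialkoxide of 4-tert-butyl 1-methyl 2-hydroxy-3-{(1R)-1-hydroxy-14-[(triisopropylsilyl)oxy]tetradecyl}-2-methylbutanedioate | [Li+].[Li+].CC(C)[Si](C(C)C)(C(C)C)OCCCCCCCCCCCCC[C@@H]([O-])C(C(=O)OC(C)(C)C)C(C)([O-])C(=O)OC | intermediate (not isolated)
10 | tert-butyl (2R)-4-hydroxy-4-methyl-5-oxo-2-{13-[(triisopropylsilyl)oxy]tridecyl}tetrahydrofuran-3-carboxylate (epimers at ring C3 and C4) | CC(C)[Si](C(C)C)(C(C)C)OCCCCCCCCCCCCC[C@H]1OC(=O)C(C)(O)C1C(=O)OC(C)(C)C | intermediate
11 | tert-butyl (2R)-4-methyl-4-[(methylsulfonyl)oxy]-5-oxo-2-{13-[(triisopropylsilyl)oxy]tridecyl}tetrahydrofuran-3-carboxylate | CC(C)[Si](C(C)C)(C(C)C)OCCCCCCCCCCCCC[C@H]1OC(=O)C(C)(OS(C)(=O)=O)C1C(=O)OC(C)(C)C | intermediate (not isolated)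
12 | tert-butyl (2R)-4-methyl-5-oxo-2-{13-[(triisopropylsilyl)oxy]tridecyl}-2,5-dihydrofuran-3-carboxylate | CC(C)[Si](C(C)C)(C(C)C)OCCCCCCCCCCCCC[C@H]1OC(=O)C(C)=C1C(=O)OC(C)(C)C | intermediate
13 | tert-butyl (2R)-2-(13-hydroxytridecyl)-4-methyl-5-oxo-2,5-dihydrofuran-3-carboxylate | OCCCCCCCCCCCCC[C@H]1OC(=O)C(C)=C1C(=O)OC(C)(C)C | intermediate
14 | tert-butyl (2R)-2-(13-acetoxytridecyl)-4-methyl-5-oxo-2,5-dihydrofuran-3-carboxylate | CC(=O)OCCCCCCCCCCCCC[C@H]1OC(=O)C(C)=C1C(=O)OC(C)(C)C | intermediate
15 | (2R)-2-(13-acetoxytridecyl)-4-methyl-5-oxo-2,5-dihydrofuran-3-carboxylic acid | CC(=O)OCCCCCCCCCCCCC[C@H]1OC(=O)C(C)=C1C(=O)O | target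

**Count**

Total steps: 8. Longest linear sequence: 8 steps (1 to 15).

**Steps most likely to fail**

Step 4. The strongly basic dianion may take a proton from the methyl group of methyl pyruvate instead of adding to its ketone, with self-condensation of the pyruvate, or the aldolate may revert before the lactone closes. The fallback keeps the same two bonds but makes the carbon–carbon bond under Lewis acid instead of lithium enolate conditions. It sets out from 6: double deprotonation with LDA and trapping with TMSCl should give the O-trimethylsilyl ether trimethylsilyl ketene acetal F1. A Mukaiyama aldol addition of F1 to 7 with TiCl4 in CH2Cl2 at −78 °C should give, after aqueous work-up, the open-chain diol diester F2. Catalytic camphorsulfonic acid in CH2Cl2 then closes the lactone, returning to the route at 10.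

Step 5. Elimination from the hindered tertiary mesylate may be slow, and prolonged exposure to amine base could erode the C5 configuration by γ-deprotonation of the butenolide once it has formed. The fallback is a base-free dehydration from 10 with the Martin sulfurane Ph2S[OC(CF3)2Ph]2 in CH2Cl2 at 0 °C. This should give 12 directly, possibly together with the exocyclic methylene lactone F3. F3 would be moved into conjugation with catalytic RhCl3·3H2O in warm ethanol, returning to the route at 12.

Step 2. The unactivated long-chain bromide may react slowly with the acetoacetate dianion, leaving time for dianion decomposition, double alkylation or O-alkylation. The fallback builds the β-keto ester by a different bond construction from 2. Lithioacetonitrile (MeCN, n-BuLi, THF, −78 °C) displaces the bromide to give 14-[(triisopropylsilyl)oxy]tetradecanenitrile F4. A Blaise reaction of F4 with tert-butyl bromoacetate and activated zinc in refluxing THF gives the enamino ester F5, which brief treatment with 1 M HCl hydrolyses to the β-keto ester, returning to the route at 5.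

**Further compounds**

F1 | step 4 | tert-butyl trimethylsilyl ketene acetal of tert-butyl (R)-3-[(trimethylsilyl)oxy]-16-[(triisopropylsilyl)oxy]hexadecanoate | CC(C)[Si](C(C)C)(C(C)C)OCCCCCCCCCCCCC[C@@H](O[Si](C)(C)C)C=C(O[Si](C)(C)C)OC(C)(C)C
F2 | step 4 | 4-tert-butyl 1-methyl 2-hydroxy-3-{(1R)-1-hydroxy-14-[(triisopropylsilyl)oxy]tetradecyl}-2-methylbutanedioate (mixture of diastereomers) | CC(C)[Si](C(C)C)(C(C)C)OCCCCCCCCCCCCC[C@@H](O)C(C(=O)OC(C)(C)C)C(C)(O)C(=O)OC
F3 | step 5 | tert-butyl (2R)-4-methylidene-5-oxo-2-{13-[(triisopropylsilyl)oxy]tridecyl}tetrahydrofuran-3-carboxylate | CC(C)[Si](C(C)C)(C(C)C)OCCCCCCCCCCCCC[C@H]1OC(=O)C(=C)C1C(=O)OC(C)(C)C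
F4 | step 2 | 14-[(triisopropylsilyl)oxy]tetradecanenitrile | CC(C)[Si](C(C)C)(C(C)C)OCCCCCCCCCCCCCC#N
F5 | step 2 | tert-butyl (Z)-3-amino-16-[(triisopropylsilyl)oxy]hexadec-2-enoate | CC(C)[Si](C(C)C)(C(C)C)OCCCCCCCCCCCCC/C(N)=C/C(=O)OC(C)(C)C
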